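## Retrosynthetic overview

1. The trans C7–OH/C8–Cl chlorohydrin comes from HCl opening at C8 of a 7,8-epoxide that lies cis to the 5,6-diol; the epoxide comes from hydroxyl-directed epoxidation of the C7=C8 alkene of a 5,6-dioxygenated 5,6-dihydrochromone.
2. Ring B (γ-pyrone: O1, C2, C3, C4, C4a, C8a) comes from a hetero-Diels–Alder reaction of an arylethyl acylketene (released from a dioxinone) with the C4a=C8a silyl enol ether of a 4-hydroxy-5-silyloxycyclohex-2-enone.
3. Ring A (carbocycle: C4a, C5, C6, C7, C8, C8a) comes from a [4+2] union of a C8a–C4a–C5–C6 ester aldehyde made from (S)-malate with (Z)-1,2-diborylethene as C7=C8, closing C6–C7 and C8–C8a in one rhodium-catalysed operation.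
4. Enabling feature: in ring A, C6 (a carbinol) and C8a (the O1-bearing ring-fusion carbon, at ketone level) are both former carbonyl carbons, 1,4-related across C4a–C5; C5 is the carbinol of (S)-malic acid; and the C7–OH/C8–Cl pair is the retron of a cis C7=C8 alkene, so C7/C8 can enter as a cis-vinylene 1,2-dianion equivalent.
5. Order of ring formation: ring A (step 8), ring B (step 10), temporary oxirane on C7/C8 (step 11, opened in step 13).

Key step: step 8

Remark: the addition to the α-silyloxy aldehyde in step 8 is assumed to follow the Felkin–Anh (1,2-anti) sense; positions in all intermediates are given in chromone numbering (O1, C2–C4, C4a, C5–C8, C8a), also for the carbons of earlier compounds that end up there.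

## Route

Step 1
Reactants: 1 isovanillin (3-hydroxy-4-methoxybenzaldehyde)
Product: 2 3-[(tert-butyldimethylsilyl)oxy]-4-methoxybenzaldehyde
Conditions: TBSCl, imidazole, DMF, rt
Reagents that add atoms: tert-butyldimethylsilyl chloride, CC(C)(C)[Si](C)(C)Cl
Why: Standard phenol silylation; the aryl silyl ether should survive the basic, thermal and oxidative steps and is removed by fluoride in step 12.

Step 2
Reactants: 2 3-[(tert-butyldimethylsilyl)oxy]-4-methoxybenzaldehyde
Product: 3 {3-[(tert-butyldimethylsilyl)oxy]-4-methoxyphenyl}methanol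
Conditions: NaBH4, MeOH, 0 °C
Reagents that add atoms: none
Why: Borohydride reduction of an aryl aldehyde to the benzylic alcohol, which should leave the aryl silyl ether intact at 0 °C.

Step 3
Reactants: 3 {3-[(tert-butyldimethylsilyl)oxy]-4-methoxyphenyl}methanol
Product: 4 4-(bromomethyl)-2-[(tert-butyldimethylsilyl)oxy]-1-methoxybenzene
Conditions: CBr4, PPh3, CH2Cl2, 0 °C
Reagents that add atoms: carbon tetrabromide, BrC(Br)(Br)Br
Why: Appel bromination converts the benzylic alcohol into the bromide under neutral conditions that spare the silyl ether.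

Step 4
Reactants: 5 2,2,6-trimethyl-4H-1,3-dioxin-4-one; 4 4-(bromomethyl)-2-[(tert-butyldimethylsilyl)oxy]-1-methoxybenzene
Product: 6 6-(2-{3-[(tert-butyldimethylsilyl)oxy]-4-methoxyphenyl}ethyl)-2,2-dimethyl-4H-1,3-dioxin-4-one
Conditions: LiN(i-Pr)2, THF, −78 °C; DMPU; then 4, −78 → −30 °C
Reagents that add atoms: none
Why: Vinylogous enolate alkylation: the lithium dienolate of the dioxinone (a masked acetoacetate) should be alkylated at its γ-carbon (the 6-methyl group) by the reactive benzylic bromide, installing the complete C2 side chain.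

Step 5
Reactants: 7 dimethyl (S)-malate
Product: 8 dimethyl (2S)-2-[(tert-butyldimethylsilyl)oxy]butanedioate
Conditions: TBSCl, imidazole, DMF, rt
Reagents that add atoms: tert-butyldimethylsilyl chloride, CC(C)(C)[Si](C)(C)Cl
Why: Silylation of the secondary alcohol; the C5 stereocentre comes from the chiral pool and is untouched, and the non-chelating silyl group prepares Felkin–Anh control in step 8.

Step 6
Reactants: 8 dimethyl (2S)-2-[(tert-butyldimethylsilyl)oxy]butanedioate
Product: 9 methyl (3S)-3-[(tert-butyldimethylsilyl)oxy]-4-oxobutanoate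
Conditions: i-Bu2AlH (1.05 equiv), CH2Cl2, −78 °C; Rochelle salt work-up
Reagents that add atoms: none
Why: Regioselective half-reduction: the ester next to the α-silyloxy group is the more electrophilic one and should be reduced to the aldehyde (C6) through a stable tetrahedral aluminate at −78 °C, leaving the distal ester (C8a) and the stereocentre intact.

Step 7
Reactants: 10 acetylene; 11 bis(pinacolato)diboron
Product: 12 (Z)-1,2-bis(4,4,5,5-tetramethyl-1,3,2-dioxaborolan-2-yl)ethene
Conditions: HC≡CH (1 atm), Pt(PPh3)4 (3 mol %), DMF, 80 °C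
Reagents that add atoms: none
Why: Zerovalent-platinum-catalysed diboration of an alkyne is a syn addition, which fixes the Z geometry of the C7=C8 linchpin.

Step 8
Reactants: 9 methyl (3S)-3-[(tert-butyldimethylsilyl)oxy]-4-oxobutanoate; 12 (Z)-1,2-bis(4,4,5,5-tetramethyl-1,3,2-dioxaborolan-2-yl)ethene
Product: 14 (4R,5S)-5-[(tert-butyldimethylsilyl)oxy]-4-hydroxycyclohex-2-en-1-one, via hydroxy alkenylboronate 13 (not isolated)
Conditions: [Rh(cod)OH]2 (3 mol %), P(t-Bu)3 (6 mol %), 1,4-dioxane–H2O (20:1), 25 °C; then dilution to 0.02 M, 60 °C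
Reagents that add atoms: none
Why: Proposed new method: boron-to-rhodium transmetalation of 12 should give a (Z)-2-borylvinyl rhodium species (monovalent rhodium) that adds 1,2 to the aldehyde carbon C6 of 9 (bond C6–C7), giving 13 held as its cyclic borate; the second boryl group then transmetalates, the (Z)-alkenylrhodium at C8 adds to the ester carbonyl C8a (bond C8–C8a), and β-methoxide elimination releases the enone and a methoxo-rhodium species that carries the cycle. The closest known reaction types are the rhodium-catalysed addition of alkenylboron reagents to aldehydes and the intramolecular acylation of alkenylrhodium intermediates by pendant esters in arylative alkyne cyclisations; new is their merger with a 1,2-diborylated cis-ethene as a vinylene 1,2-dianion equivalent. Ring A is closed by 6-exo-trig attack on the ester C=O, which requires the cis geometry of 12; this should be retained because both transmetalations proceed with retention. The new stereocentre C6 is set in the first addition by Felkin–Anh control from the C5 silyloxy group (1,2-anti, hence the cis-5,6-dioxygenation and 4R in 14), while C5 is carried from malate. The step needs aldehyde-before-ester chemoselectivity in the intermolecular event, and the ring closure must beat lactonisation of the C6 alkoxide and conjugate addition of alkenylrhodium to enone already formed; the far greater electrophilicity of the aldehyde, the masking of the alkoxide as a boron ester and high dilution in the second stage are meant to secure this.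

Step 9
Reactants: 14 (4R,5S)-5-[(tert-butyldimethylsilyl)oxy]-4-hydroxycyclohex-2-en-1-one
Product: 15 (5R,6S)-6-[(tert-butyldimethylsilyl)oxy]-2,5-bis[(trimethylsilyl)oxy]cyclohexa-1,3-diene
Conditions: LiN(i-Pr)2 (2.5 equiv), Me3SiCl (3 equiv), THF, −78 °C (in situ quench)
Reagents that add atoms: chlorotrimethylsilane, C[Si](C)(C)Cl
Why: Kinetic α′-deprotonation of the enone at C4a with immediate silyl trapping should give the cross-conjugated silyl enol ether (C4a=C8a) before the β-silyloxy enolate can eliminate, and the C6 hydroxyl is silylated in the same operation (silyl enol ether formation).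

Step 10
Reactants: 15 (5R,6S)-6-[(tert-butyldimethylsilyl)oxy]-2,5-bis[(trimethylsilyl)oxy]cyclohexa-1,3-diene; 6 6-(2-{3-[(tert-butyldimethylsilyl)oxy]-4-methoxyphenyl}ethyl)-2,2-dimethyl-4H-1,3-dioxin-4-one
Product: 19 (5S,6R)-5-[(tert-butyldimethylsilyl)oxy]-2-(2-{3-[(tert-butyldimethylsilyl)oxy]-4-methoxyphenyl}ethyl)-6-hydroxy-5,6-dihydro-4H-chromen-4-one, via acylketene 16 (not isolated), via cycloadduct 17 (not isolated), via trimethylsilyl ether 18 (not isolated)
Conditions: toluene, 110 °C; then PPTS (cat.), MeOH, 0 °C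
Reagents that add atoms: none
Why: Thermal retro-[4+2] of the dioxinone releases acylketene 16, which should add as a heterodiene to the electron-rich enol ether C4a=C8a (ketene carbon to C4a, acyl oxygen to C8a; hetero-Diels–Alder reaction), after which loss of Me3SiOH from 17 aromatises ring B to the γ-pyrone and mild methanolysis frees the C6 hydroxyl without touching the tert-butyldimethylsilyl ethers.

Step 11
Reactants: 19 (5S,6R)-5-[(tert-butyldimethylsilyl)oxy]-2-(2-{3-[(tert-butyldimethylsilyl)oxy]-4-methoxyphenyl}ethyl)-6-hydroxy-5,6-dihydro-4H-chromen-4-one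
Product: 20 (5S,6R,7S,8S)-5-[(tert-butyldimethylsilyl)oxy]-2-(2-{3-[(tert-butyldimethylsilyl)oxy]-4-methoxyphenyl}ethyl)-7,8-epoxy-6-hydroxy-5,6,7,8-tetrahydro-4H-chromen-4-one
Conditions: VO(acac)2 (5 mol %), t-BuOOH (1.5 equiv), CH2Cl2, 0 °C → rt
Reagents that add atoms: tert-butyl hydroperoxide, CC(C)(C)OO
Why: Vanadium-catalysed hydroxyl-directed epoxidation of a cyclic allylic alcohol should deliver oxygen to C7=C8 on the face of the C6 hydroxyl, setting C7 and C8 cis to the 5,6-dioxygen pair.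

Step 12
Reactants: 20 (5S,6R,7S,8S)-5-[(tert-butyldimethylsilyl)oxy]-2-(2-{3-[(tert-butyldimethylsilyl)oxy]-4-methoxyphenyl}ethyl)-7,8-epoxy-6-hydroxy-5,6,7,8-tetrahydro-4H-chromen-4-one
Product: 21 (5S,6S,7S,8S)-7,8-epoxy-5,6-dihydroxy-2-[2-(3-hydroxy-4-methoxyphenyl)ethyl]-5,6,7,8-tetrahydro-4H-chromen-4-one
Conditions: Bu4NF (2.5 equiv), AcOH (2.5 equiv), THF, 0 °C
Reagents that add atoms: none
Why: Buffered fluoride desilylation should remove the aryl and the secondary silyl ether while the epoxide stays closed, because the cis C6 hydroxyl cannot attack it from the rear (no Payne rearrangement) and buffered fluoride is a poor nucleophile for epoxides.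

Step 13
Reactants: 21 (5S,6S,7S,8S)-7,8-epoxy-5,6-dihydroxy-2-[2-(3-hydroxy-4-methoxyphenyl)ethyl]-5,6,7,8-tetrahydro-4H-chromen-4-one
Product: 22 (5S,6S,7S,8R)-8-chloro-5,6,7-trihydroxy-2-[2-(3-hydroxy-4-methoxyphenyl)ethyl]-5,6,7,8-tetrahydro-4H-chromen-4-one (target)
Conditions: HCl (1 M in Et2O, 1.5 equiv), THF, −20 → 0 °C
Reagents that add atoms: hydrogen chloride, Cl
Why: Acid-promoted trans opening of the epoxide by chloride should occur at C8, the position activated by the adjacent pyranone π-system and less hindered than C7 (which is flanked by the C6 carbinol); inversion at C8 with the C7–O bond untouched gives the 8-chloro-7-hydroxy trans-chlorohydrin (epoxide ring opening).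

## Compound list

1 | isovanillin (3-hydroxy-4-methoxybenzaldehyde) | COc1ccc(C=O)cc1O | starting material
2 | 3-[(tert-butyldimethylsilyl)oxy]-4-methoxybenzaldehyde | COc1ccc(C=O)cc1O[Si](C)(C)C(C)(C)C | intermediate
3 | {3-[(tert-butyldimethylsilyl)oxy]-4-methoxyphenyl}methanol | COc1ccc(CO)cc1O[Si](C)(C)C(C)(C)C | intermediate
4 | 4-(bromomethyl)-2-[(tert-butyldimethylsilyl)oxy]-1-methoxybenzene | COc1ccc(CBr)cc1O[Si](C)(C)C(C)(C)C | intermediate
5 | 2,2,6-trimethyl-4H-1,3-dioxin-4-one | CC1=CC(=O)OC(C)(C)O1 | starting material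
6 | 6-(2-{3-[(tert-butyldimethylsilyl)oxy]-4-methoxyphenyl}ethyl)-2,2-dimethyl-4H-1,3-dioxin-4-one | COc1ccc(CCC2=CC(=O)OC(C)(C)O2)cc1O[Si](C)(C)C(C)(C)C | intermediate
7 | dimethyl (S)-malate | COC(=O)C[C@H](O)C(=O)OC | starting material
8 | dimethyl (2S)-2-[(tert-butyldimethylsilyl)oxy]butanedioate | COC(=O)C[C@H](O[Si](C)(C)C(C)(C)C)C(=O)OC | intermediate
9 | methyl (3S)-3-[(tert-butyldimethylsilyl)oxy]-4-oxobutanoate | COC(=O)C[C@H](O[Si](C)(C)C(C)(C)C)C=O | intermediate
10 | acetylene | C#C | starting material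
11 | bis(pinacolato)diboron | CC1(C)OB(OC1(C)C)B1OC(C)(C)C(C)(C)O1 | starting material
12 | (Z)-1,2-bis(4,4,5,5-tetramethyl-1,3,2-dioxaborolan-2-yl)ethene | CC1(C)OB(/C=C\B2OC(C)(C)C(C)(C)O2)OC1(C)C | intermediate
13 | methyl (3S,4R,5Z)-3-[(tert-butyldimethylsilyl)oxy]-4-hydroxy-6-(4,4,5,5-tetramethyl-1,3,2-dioxaborolan-2-yl)hex-5-enoate (or its cyclic borate) | COC(=O)C[C@H](O[Si](C)(C)C(C)(C)C)[C@H](O)/C=C\B1OC(C)(C)C(C)(C)O1 | intermediate (not isolated)
14 | (4R,5S)-5-[(tert-butyldimethylsilyl)oxy]-4-hydroxycyclohex-2-en-1-one | O=C1C=C[C@@H](O)[C@@H](O[Si](C)(C)C(C)(C)C)C1 | intermediate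
15 | (5R,6S)-6-[(tert-butyldimethylsilyl)oxy]-2,5-bis[(trimethylsilyl)oxy]cyclohexa-1,3-diene | C[Si](C)(C)OC1=C[C@H](O[Si](C)(C)C(C)(C)C)[C@H](O[Si](C)(C)C)C=C1 | intermediate
16 | 5-{3-[(tert-butyldimethylsilyl)oxy]-4-methoxyphenyl}-3-oxopent-1-en-1-one (acylketene) | COc1ccc(CCC(=O)C=C=O)cc1O[Si](C)(C)C(C)(C)C | intermediate (not isolated)
17 | (5S,6R)-5-[(tert-butyldimethylsilyl)oxy]-2-(2-{3-[(tert-butyldimethylsilyl)oxy]-4-methoxyphenyl}ethyl)-6,8a-bis[(trimethylsilyl)oxy]-4a,5,6,8a-tetrahydro-4H-chromen-4-one (C4a and C8a not assigned; both are lost on aromatisation) | COc1ccc(CCC2=CC(=O)C3C(O[Si](C)(C)C)(O2)C=C[C@@H](O[Si](C)(C)C)[C@H]3O[Si](C)(C)C(C)(C)C)cc1O[Si](C)(C)C(C)(C)C | intermediate (not isolated)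
18 | (5S,6R)-5-[(tert-butyldimethylsilyl)oxy]-2-(2-{3-[(tert-butyldimethylsilyl)oxy]-4-methoxyphenyl}ethyl)-6-[(trimethylsilyl)oxy]-5,6-dihydro-4H-chromen-4-one | COc1ccc(CCc2cc(=O)c3c(o2)C=C[C@@H](O[Si](C)(C)C)[C@H]3O[Si](C)(C)C(C)(C)C)cc1O[Si](C)(C)C(C)(C)C | intermediate (not isolated)
19 | (5S,6R)-5-[(tert-butyldimethylsilyl)oxy]-2-(2-{3-[(tert-butyldimethylsilyl)oxy]-4-methoxyphenyl}ethyl)-6-hydroxy-5,6-dihydro-4H-chromen-4-one | COc1ccc(CCc2cc(=O)c3c(o2)C=C[C@@H](O)[C@H]3O[Si](C)(C)C(C)(C)C)cc1O[Si](C)(C)C(C)(C)C | intermediate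
20 | (5S,6R,7S,8S)-5-[(tert-butyldimethylsilyl)oxy]-2-(2-{3-[(tert-butyldimethylsilyl)oxy]-4-methoxyphenyl}ethyl)-7,8-epoxy-6-hydroxy-5,6,7,8-tetrahydro-4H-chromen-4-one (epoxide cis to 6-OH) | COc1ccc(CCc2cc(=O)c3c(o2)[C@H]4O[C@H]4[C@@H](O)[C@H]3O[Si](C)(C)C(C)(C)C)cc1O[Si](C)(C)C(C)(C)C | intermediate
21 | (5S,6S,7S,8S)-7,8-epoxy-5,6-dihydroxy-2-[2-(3-hydroxy-4-methoxyphenyl)ethyl]-5,6,7,8-tetrahydro-4H-chromen-4-one | COc1ccc(CCc2cc(=O)c3c(o2)[C@H]4O[C@H]4[C@@H](O)[C@H]3O)cc1O | intermediate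
22 | (5S,6S,7S,8R)-8-chloro-5,6,7-trihydroxy-2-[2-(3-hydroxy-4-methoxyphenyl)ethyl]-5,6,7,8-tetrahydro-4H-chromen-4-one | COc1ccc(CCc2cc(=O)c3c(o2)[C@H](Cl)[C@@H](O)[C@@H](O)[C@H]3O)cc1O | target

## Step count and risks

Total step count: 13. Longest linear sequence: 8 steps (steps 1–4 then 10–13, or steps 5, 6, 8–13).

Steps most likely to fail:

1. Step 8 (proposed new method). The alkenylrhodium formed from the second boryl group may be protonated or may add in conjugate fashion to enone already formed faster than it acylates the ester; the C6 alkoxide may lactonise onto the ester; and facial selectivity at C6 may be low. Fallback with known chemistry, from 9 back to 14: CH2=CHMgBr (THF, −78 °C) adds to the aldehyde under Felkin–Anh control and the alkoxide closes onto the ester on warming to give (4S,5R)-4-[(tert-butyldimethylsilyl)oxy]-5-ethenyloxolan-2-one F1. Me(MeO)NH·HCl/AlMe3 opens the lactone to the hydroxy Weinreb amide (3S,4R)-3-[(tert-butyldimethylsilyl)oxy]-4-hydroxy-N-methoxy-N-methylhex-5-enamide F2. Excess CH2=CHMgBr converts it into (5S,6R)-5-[(tert-butyldimethylsilyl)oxy]-6-hydroxyocta-1,7-dien-3-one F3. Ring-closing metathesis with second-generation Grubbs catalyst then forms C7=C8 and returns 14.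

2. Step 10. The silyloxy diene 15 may aromatise by loss of silanol at 110 °C before the acylketene is trapped, or the acylketene may dimerise. Fallback at low temperature, from 4 and 15 back to 18: bromide 4 and allenylmagnesium bromide give 4-(but-3-yn-1-yl)-2-[(tert-butyldimethylsilyl)oxy]-1-methoxybenzene F4. n-BuLi then DMF give 5-{3-[(tert-butyldimethylsilyl)oxy]-4-methoxyphenyl}pent-2-ynal F5. The lithium enolate released from 15 with MeLi (THF, −78 °C) adds to F5 to give the aldol (4R,5S)-5-[(tert-butyldimethylsilyl)oxy]-6-(5-{3-[(tert-butyldimethylsilyl)oxy]-4-methoxyphenyl}-1-hydroxypent-2-yn-1-yl)-4-[(trimethylsilyl)oxy]cyclohex-2-en-1-one F6. Dess–Martin periodinane oxidises it to the alkynyl 1,3-diketone (4R,5S)-5-[(tert-butyldimethylsilyl)oxy]-6-(5-{3-[(tert-butyldimethylsilyl)oxy]-4-methoxyphenyl}pent-2-ynoyl)-4-[(trimethylsilyl)oxy]cyclohex-2-en-1-one F7. Its enol should close 6-endo-dig onto the ynone (Et2NH cat., rt) to give 18, which is methanolysed to 19 as in step 10.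

3. Step 11. Oxygen transfer to the pyranone-conjugated alkene may be slow, so that vanadium oxidises the allylic alcohol instead (dienone, then aromatisation), or the C5 silyl ether may erode the syn selectivity. Fallback, from 19 back to 21: Boc2O/DMAP gives the C6 tert-butyl carbonate (5S,6R)-6-[(tert-butoxycarbonyl)oxy]-5-[(tert-butyldimethylsilyl)oxy]-2-(2-{3-[(tert-butyldimethylsilyl)oxy]-4-methoxyphenyl}ethyl)-5,6-dihydro-4H-chromen-4-one F8. I2 (MeCN, −20 °C) triggers a 5-exo iodocarbonate cyclisation in which the C6 oxygen delivers the carbonate oxygen to C7 on its own face and iodide adds anti at C8, giving (5S,6R,7S,8R)-5-[(tert-butyldimethylsilyl)oxy]-2-(2-{3-[(tert-butyldimethylsilyl)oxy]-4-methoxyphenyl}ethyl)-8-iodo-6,7-(carbonyldioxy)-5,6,7,8-tetrahydro-4H-chromen-4-one F9. K2CO3/MeOH cleaves the carbonate and the aryl silyl ether, and the C7 alkoxide displaces the trans iodide to give the same syn epoxide as (5S,6R,7S,8S)-5-[(tert-butyldimethylsilyl)oxy]-7,8-epoxy-6-hydroxy-2-[2-(3-hydroxy-4-methoxyphenyl)ethyl]-5,6,7,8-tetrahydro-4H-chromen-4-one F10. Bu4NF/AcOH removes the remaining silyl ether and joins the route at 21.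

## Further compounds

F1 | step 8 | (4S,5R)-4-[(tert-butyldimethylsilyl)oxy]-5-ethenyloxolan-2-one | O=C1C[C@H](O[Si](C)(C)C(C)(C)C)[C@@H](C=C)O1
F2 | step 8 | (3S,4R)-3-[(tert-butyldimethylsilyl)oxy]-4-hydroxy-N-methoxy-N-methylhex-5-enamide | CON(C)C(=O)C[C@H](O[Si](C)(C)C(C)(C)C)[C@H](O)C=C
F3 | step 8 | (5S,6R)-5-[(tert-butyldimethylsilyl)oxy]-6-hydroxyocta-1,7-dien-3-one | C=CC(=O)C[C@H](O[Si](C)(C)C(C)(C)C)[C@H](O)C=C
F4 | step 10 | 4-(but-3-yn-1-yl)-2-[(tert-butyldimethylsilyl)oxy]-1-methoxybenzene | COc1ccc(CCC#C)cc1O[Si](C)(C)C(C)(C)C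
F5 | step 10 | 5-{3-[(tert-butyldimethylsilyl)oxy]-4-methoxyphenyl}pent-2-ynal | COc1ccc(CCC#CC=O)cc1O[Si](C)(C)C(C)(C)C
F6 | step 10 | (4R,5S)-5-[(tert-butyldimethylsilyl)oxy]-6-(5-{3-[(tert-butyldimethylsilyl)oxy]-4-methoxyphenyl}-1-hydroxypent-2-yn-1-yl)-4-[(trimethylsilyl)oxy]cyclohex-2-en-1-one (new centres not assigned) | COc1ccc(CCC#CC(O)C2C(=O)C=C[C@@H](O[Si](C)(C)C)[C@H]2O[Si](C)(C)C(C)(C)C)cc1O[Si](C)(C)C(C)(C)C
F7 | step 10 | (4R,5S)-5-[(tert-butyldimethylsilyl)oxy]-6-(5-{3-[(tert-butyldimethylsilyl)oxy]-4-methoxyphenyl}pent-2-ynoyl)-4-[(trimethylsilyl)oxy]cyclohex-2-en-1-one | COc1ccc(CCC#CC(=O)C2C(=O)C=C[C@@H](O[Si](C)(C)C)[C@H]2O[Si](C)(C)C(C)(C)C)cc1O[Si](C)(C)C(C)(C)C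
F8 | step 11 | (5S,6R)-6-[(tert-butoxycarbonyl)oxy]-5-[(tert-butyldimethylsilyl)oxy]-2-(2-{3-[(tert-butyldimethylsilyl)oxy]-4-methoxyphenyl}ethyl)-5,6-dihydro-4H-chromen-4-one | COc1ccc(CCc2cc(=O)c3c(o2)C=C[C@@H](OC(=O)OC(C)(C)C)[C@H]3O[Si](C)(C)C(C)(C)C)cc1O[Si](C)(C)C(C)(C)C
F9 | step 11 | (5S,6R,7S,8R)-5-[(tert-butyldimethylsilyl)oxy]-2-(2-{3-[(tert-butyldimethylsilyl)oxy]-4-methoxyphenyl}ethyl)-8-iodo-6,7-(carbonyldioxy)-5,6,7,8-tetrahydro-4H-chromen-4-one (cyclic carbonate on O6/O7, iodide trans to O7) | COc1ccc(CCc2cc(=O)c3c(o2)[C@H](I)[C@H]4OC(=O)O[C@H]4[C@H]3O[Si](C)(C)C(C)(C)C)cc1O[Si](C)(C)C(C)(C)C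
F10 | step 11 | (5S,6R,7S,8S)-5-[(tert-butyldimethylsilyl)oxy]-7,8-epoxy-6-hydroxy-2-[2-(3-hydroxy-4-methoxyphenyl)ethyl]-5,6,7,8-tetrahydro-4H-chromen-4-one | COc1ccc(CCc2cc(=O)c3c(o2)[C@H]4O[C@H]4[C@@H](O)[C@H]3O[Si](C)(C)C(C)(C)C)cc1O
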